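The data were computed for substances that don't exist, and the scatter is random.

You want to know how L stands to Q in this flask at 2.5 h, so first you need to know how much D has gone by then.

| flask | D | remark | time |
|---|---|---|---|
| east | 0.80 M | the very flask that is asked about, followed so far |  |
| south-west | 1.2 M | run made earlier |  |
| flask | 0.80 M |  | 2.5 h |

| run | time / min | L / % | Q / % |
|---|---|---|---|
| east | 6.00 | 1 | 7 |
| east | 12.0 | 1 | 13 |
| east | 20.0 | 3 | 22 |
| east | 25.0 | 5 | 28 |
| east | 30.0 | 4 | 27 |
| east | 40.0 | 5 | 34 |
| east | 50.0 | 2 | 42 |
| south-west | 8.00 | 1 | 14 |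
| south-west | 12.0 | 0 | 16 |
| south-west | 20.0 | 1 | 26 |
| south-west | 30.0 | 4 | 31 |
| south-west | 50.0 | 4 | 46 |
| south-west | 60.0 | 1 | 47 |
| south-west | 120 | 4 | 70 |

(each reading ± 2 percentage points)

- ratio of L to Q at 80 s
- ratio of L to Q at 15 min
- ratio of L to Q at 2.5 h
- which of L and Q there is more of at 2.5 h

- a reading or a percentage of Q counts all its forms, free or not

Take Q plus L as the D that has gone. The east run shows 44.0% gone after 50.0 min, which gives a first-order constant of 0.696 h⁻¹. The south-west run has a charge 1.50 times the east charge. It shows 74.0% gone after 120 min, which gives 0.674 h⁻¹. The two constants are nearly equal. So freeze the later one as a half-life, 1.03 h, and call it the charge-free half-life of D, an apparent first-order half-life.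

But is it constant in time? The east run at 20.0 min gives a faster 0.863 h⁻¹. That doubt is real, yet the south-west constant is read late, and 2.5 h lies 30.0 min beyond its last reading. So you keep it, and you reckon that at 2.5 h this flask holds 18.6% of its D, with 81.4% shared between Q and L.

Is L a constant share of Q? The south-west run objects. From 30.0 min to 120 min Q climbs from 31% to 70%, while L reads 4% at the first of these times and 4% at the last. So I take L as flat at the mean of the last four readings of both runs, 3.62%. My ratio at 2.5 h is then 0.0466, with Q ahead. For 80 s I commit to no number, since the first east reading of L, 1%, sits inside the scatter of 2 percentage points.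

The forecast gave 0.09, 0.09 and 0.08 for the three ratios, with Q in the lead, on “parallel formation with a constant ratio”, so at 2.5 h it stands above my 0.0466.

    D ⇌ Q (K = 0.330, k = 1.02 h⁻¹)
    Q ⇌ L (K = 2.45, k = 0.634 h⁻¹)
    J ⇌ Q, rate k3*(cs3 - [Q]) while solid is left; crystals form when [Q] > cs3 (solubility = 13.0 mM, k = 8.20 h⁻¹)

At 2.50 h this flask holds Q at 74.8%, crystals J counted, and D at 19.5%, against the 18.6% reckoned from 1.03 h. L stands at 5.68%, higher than my flat 3.62%. The neighbour charged with 2.0 M holds D at 17.2%, against the same 18.6%. Taken by itself, both ways together, the step between D and dissolved Q has a relaxation half-life of 0.169 h, short against 2.5 h. The step between dissolved Q and L, taken the same way, has a longer one, 0.776 h, and in this flask the ratio of L to Q climbs from 0.00715 at 80 s through 0.0542 at 15 min to 0.0759 at 2.5 h.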